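In a one-step world, enzyme turns starting material into product and the rate per amount of starting material scales with the enzyme charged, so the 2 µM runs should lose their fraction of starting material twice as fast as the east run at 1 µM.

| setting | south | north | east | flask |
|---|---|---|---|---|
| starting material | 0.010 M | 0.040 M | 0.020 M | 0.020 M |
| enzyme | 2 µM | 2 µM | 1 µM | 2.0 µM |
| impurity | 0.51 µM | 0.51 µM | 0.51 µM | 0.51 µM |
| remark | run made earlier | run made earlier | run made earlier |  |

- south (time / min: product / %): 5.00: 95; 10.0: 100; 15.0: 100; 20.0: 100; 25.0: 101
- north (time / min: product / %): 5.00: 94; 10.0: 97; 15.0: 100; 20.0: 104; 25.0: 99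
- east (time / min: product / %): 2.00: 31; 4.00: 49; 6.00: 66; 12.0: 92; 25.0: 101

(scatter of a reading: 2 percentage points)

1. factor on the rate of making product when 5.0 % of the starting material are converted if enzyme is charged twice over
2. factor on the rate when 5.0 % of the starting material are converted if enzyme is charged at 20 µM instead

- the analysis behind the earlier runs scatters by 2 percentage points, standard deviation

We test this with k, minus the logarithm of the fraction left, divided by time. The reading is 0.180 min⁻¹ for the east run at 6.00 min, against 0.599 min⁻¹ for south and 0.563 min⁻¹ for north at 5.00 min. The mean of south and north, which charge 0.010 M and 0.040 M of starting material, over east reads 3.23, though each reading scatters by 2 percentage points.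

So we compare two amounts, enzyme and impurity. We suppose each impurity removes one enzyme, which makes impurity the limiting reagent of that loss, at a quarter of the enzyme in the flask. Then W, the working enzyme, is enzyme charged minus impurity charged:

W = 2.0 µM − 0.51 µM = 1.49 µM

This gives 3.04 between the earlier runs. We take the rate as proportional to W; with the same charge of starting material and at equal conversion, starting material cancels, so our factors for the flask are:

doubled: (4.00 µM − 0.51 µM) / W = 2.34

20 µM: (20 µM − 0.51 µM) / W = 13.1

The forecast says the same, 2.34 and 13.1, reading the impurity “as a tight, stoichiometric inhibitor”.

    enzyme + impurity → spent catalyst (k = 1.00 × 10⁵ M⁻¹ s⁻¹)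
    starting material + enzyme → product + enzyme, rate k2*[starting material]*[enzyme]/(1 + ([starting material]/Km2)) (23.0 mM, k = 9500 M⁻¹ s⁻¹)

The flask gives 2.19 and 11.7. At 0.0920 min, spent catalyst is 16.1 % of the catalyst in the flask. At that moment the flask still holds 1.68 µM of enzyme, more than W. With that as the divisor, W for the 20 µM flask, 19.5 µM, gives 11.6, and that flask's simulated factor is 11.7.

(The runs were computed for substances that don't exist; scatter was added.)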